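## Retrosynthetic overview

1. Kurarinone ⇐ removal of three MOM ethers from the (2S)-flavanone 22; C2 is fixed by a catalyst-controlled transfer-hydrogenation kinetic resolution of the C2-epimeric flavanone 21.
2. Ring C is the only ring built (last, step 10): oxa-Michael closure of a 2'-hydroxychalcone made by Claisen–Schmidt condensation of the ring A acetophenone 17 with the ring B aldehyde 19; rings A and B are bought as arenes.
3. Acetophenone 17 ⇐ two directed ortho-metalations of 5-methoxyresorcinol bis-MOM ether 11: first C-alkylation with (S)-lavandulyl iodide 9 between the two OMOM groups, then acetylation.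
4. Iodide 9 ⇐ (S)-lavandulol 8 ⇐ Evans deconjugative α-prenylation of the N-senecioyl (S)-4-benzyloxazolidinone 4, which sets the side-chain stereocentre.

Assumption: enantiopure (S)-lavandulol is not taken as purchasable and is made. "Lavandulyl" means 5-methyl-2-(prop-1-en-2-yl)hex-4-en-1-yl; its (R) descriptor on an arene is the same spatial arrangement as (S) in lavandulol and its iodide, because CH2Ar ranks below isopropenyl while CH2OH and CH2I rank above it.

## Route

Step 1
Reactants: 1 (4S)-4-benzyl-1,3-oxazolidin-2-one; 2 3-methylbut-2-enoyl chloride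
Product: 4 (4S)-4-benzyl-3-(3-methylbut-2-enoyl)-1,3-oxazolidin-2-one, via N-lithio oxazolidinone 3 (not isolated)
Conditions: n-BuLi, THF, −78 °C; then 2, −78 → 0 °C
Reagents that add atoms: none
Why: N-acylation of the lithiated Evans auxiliary by the acid chloride; no stereocentre is created.

Step 2
Reactants: 4 (4S)-4-benzyl-3-(3-methylbut-2-enoyl)-1,3-oxazolidin-2-one; 5 1-bromo-3-methylbut-2-ene (prenyl bromide)
Product: 7 (4S)-4-benzyl-3-[(2S)-5-methyl-2-(prop-1-en-2-yl)hex-4-enoyl]-1,3-oxazolidin-2-one, via sodium Z-dienolate 6 (not isolated)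
Conditions: NaN(SiMe3)2, THF, −78 °C; then 5, −78 → −40 °C; AcOH quench
Reagents that add atoms: none
Why: Evans deconjugative alkylation: γ-deprotonation gives the chelated Z(O)-dienolate, which is prenylated at the α-carbon on the face opposite the benzyl group, setting the (2S) centre and moving the alkene into the isopropenyl position.

Step 3
Reactants: 7 (4S)-4-benzyl-3-[(2S)-5-methyl-2-(prop-1-en-2-yl)hex-4-enoyl]-1,3-oxazolidin-2-one
Product: 8 (S)-lavandulol, (2S)-5-methyl-2-(prop-1-en-2-yl)hex-4-en-1-ol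
Conditions: LiBH4, MeOH (1 equiv.), Et2O, 0 °C
Reagents that add atoms: none
Why: Reductive cleavage of the imide by LiBH4 gives the primary alcohol without touching the α-stereocentre or the alkenes, and returns the auxiliary.

Step 4
Reactants: 8 (S)-lavandulol
Product: 9 (S)-lavandulyl iodide, (3S)-3-(iodomethyl)-2,6-dimethylhepta-1,5-diene
Conditions: PPh3, imidazole, I2, CH2Cl2, 0 °C → rt, dark
Reagents that add atoms: iodine [I][I]
Why: Appel-type iodination by SN2 at the primary carbon, so the adjacent stereocentre is unaffected.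

Step 5
Reactants: 10 5-methoxybenzene-1,3-diol (5-methoxyresorcinol)
Product: 11 1-methoxy-3,5-bis(methoxymethoxy)benzene
Conditions: NaH, MOMCl, DMF, 0 °C → rt
Reagents that add atoms: chloromethyl methyl ether (MOMCl) COCCl
Why: Williamson O-alkylation of both phenoxides gives the bis-MOM ether whose acetal groups later direct metalation.

Step 6
Reactants: 11 1-methoxy-3,5-bis(methoxymethoxy)benzene; 9 (S)-lavandulyl iodide
Product: 13 5-methoxy-1,3-bis(methoxymethoxy)-2-[(2R)-5-methyl-2-(prop-1-en-2-yl)hex-4-en-1-yl]benzene, via aryllithium 12 (not isolated)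
Conditions: n-BuLi, THF, 0 °C → rt; then copper iodide CuI (10 mol %), 9, −20 °C → rt
Reagents that add atoms: none
Why: Directed ortho-metalation occurs at the position flanked by both OMOM groups, and copper-assisted SN2 displacement of the primary iodide leaves the side-chain centre untouched (S becomes R only through the priority change).

Step 7
Reactants: 13 5-methoxy-1,3-bis(methoxymethoxy)-2-[(R)-lavandulyl]benzene; 14 N-methoxy-N-methylacetamide
Product: 16 1-{6-methoxy-2,4-bis(methoxymethoxy)-3-[(R)-lavandulyl]phenyl}ethan-1-one, via aryllithium 15 (not isolated)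
Conditions: n-BuLi, THF, 0 °C; then 14, −78 °C → rt; H2O quench
Reagents that add atoms: none
Why: Second directed ortho-metalation at the only ring position type left (between OMOM and OMe, two equivalent sites) and Weinreb amide acylation, whose stable tetrahedral adduct prevents over-addition.

Step 8
Reactants: 16 1-{6-methoxy-2,4-bis(methoxymethoxy)-3-[(R)-lavandulyl]phenyl}ethan-1-one
Product: 17 1-{2-hydroxy-6-methoxy-4-(methoxymethoxy)-3-[(R)-lavandulyl]phenyl}ethan-1-one
Conditions: HCl (cat.), MeOH, 0 °C → rt, stopped at mono-deprotection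
Reagents that add atoms: none
Why: Acid-catalysed acetal cleavage is fastest for the MOM ether ortho to the ketone (carbonyl-assisted, product phenol hydrogen-bonded), so the para MOM ether survives.

Step 9
Reactants: 18 2,4-dihydroxybenzaldehyde
Product: 19 2,4-bis(methoxymethoxy)benzaldehyde
Conditions: NaH, MOMCl, DMF, 0 °C → rt
Reagents that add atoms: chloromethyl methyl ether (MOMCl) COCCl
Why: Williamson O-alkylation of both phenoxides protects ring B for the basic condensation.

Step 10
Reactants: 17 1-{2-hydroxy-6-methoxy-4-(methoxymethoxy)-3-[(R)-lavandulyl]phenyl}ethan-1-one; 19 2,4-bis(methoxymethoxy)benzaldehyde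
Product: 21 2-[2,4-bis(methoxymethoxy)phenyl]-5-methoxy-7-(methoxymethoxy)-8-[(R)-lavandulyl]-2,3-dihydro-4H-chromen-4-one as a ca. 1:1 mixture of C2 epimers, via 2'-hydroxychalcone 20 (not isolated)
Conditions: KOH (aq. 50 %), EtOH, rt; then AcOH to pH 7–8, reflux
Reagents that add atoms: none
Why: Claisen–Schmidt aldol condensation gives the E-chalcone, and the acetate-buffered 6-endo oxa-Michael addition of the 2'-phenol closes ring C without facial control, so both C2 epimers form.

Step 11
Reactants: 21 flavanone as C2-epimer mixture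
Product: 22 (2S)-2-[2,4-bis(methoxymethoxy)phenyl]-5-methoxy-7-(methoxymethoxy)-8-[(R)-lavandulyl]-2,3-dihydro-4H-chromen-4-one
Conditions: Cp*RhCl[(R,R)-TsDPEN] (1 mol %; Cp* = C5Me5, TsDPEN = TsNCHPhCHPhNH2), HCO2H/Et3N (5:2), EtOAc, rt, to ca. 52 % conversion; chromatography
Reagents that add atoms: none
Why: Noyori–Ikariya asymmetric transfer hydrogenation run as a kinetic resolution: the (R,R)-catalyst gives 4R alcohols, which is matched only for the 2R epimer (cis-(2R,4R)-flavan-4-ol), so the (2S)-ketone is recovered and separated from the alcohol.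

Step 12
Reactants: 22 (2S)-tri-MOM flavanone
Product: 23 kurarinone, (2S)-2-(2,4-dihydroxyphenyl)-7-hydroxy-5-methoxy-8-[(2R)-5-methyl-2-(prop-1-en-2-yl)hex-4-en-1-yl]-2,3-dihydro-4H-chromen-4-one
Conditions: HCl (3 M aq.), MeOH, rt → 40 °C, short reaction time
Reagents that add atoms: none
Why: Acid-catalysed acetal exchange removes the three aryl MOM ethers under conditions mild enough to leave C2, the lavandulyl alkenes and the methyl ether untouched.

## Compound list

1 | (4S)-4-benzyl-1,3-oxazolidin-2-one | O=C1N[C@@H](Cc2ccccc2)CO1 | starting material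
2 | 3-methylbut-2-enoyl chloride | CC(C)=CC(=O)Cl | starting material
3 | N-lithio-(4S)-4-benzyl-1,3-oxazolidin-2-one | [Li]N1[C@@H](Cc2ccccc2)COC1=O | intermediate (not isolated)
4 | (4S)-4-benzyl-3-(3-methylbut-2-enoyl)-1,3-oxazolidin-2-one | CC(C)=CC(=O)N1[C@@H](Cc2ccccc2)COC1=O | intermediate
5 | 1-bromo-3-methylbut-2-ene | CC(C)=CCBr | starting material
6 | sodium Z(O)-dienolate of 4 | C=C(C)/C=C(\[O-])N1[C@@H](Cc2ccccc2)COC1=O.[Na+] | intermediate (not isolated)
7 | (4S)-4-benzyl-3-[(2S)-5-methyl-2-(prop-1-en-2-yl)hex-4-enoyl]-1,3-oxazolidin-2-one | C=C(C)[C@H](CC=C(C)C)C(=O)N1[C@@H](Cc2ccccc2)COC1=O | intermediate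
8 | (S)-lavandulol, (2S)-5-methyl-2-(prop-1-en-2-yl)hex-4-en-1-ol | C=C(C)[C@H](CC=C(C)C)CO | intermediate
9 | (S)-lavandulyl iodide, (3S)-3-(iodomethyl)-2,6-dimethylhepta-1,5-diene | C=C(C)[C@H](CC=C(C)C)CI | intermediate
10 | 5-methoxybenzene-1,3-diol | COc1cc(O)cc(O)c1 | starting material
11 | 1-methoxy-3,5-bis(methoxymethoxy)benzene | COCOc1cc(OC)cc(OCOC)c1 | intermediate
12 | [4-methoxy-2,6-bis(methoxymethoxy)phenyl]lithium | [Li]c1c(OCOC)cc(OC)cc1OCOC | intermediate (not isolated)
13 | 5-methoxy-1,3-bis(methoxymethoxy)-2-[(2R)-5-methyl-2-(prop-1-en-2-yl)hex-4-en-1-yl]benzene | C=C(C)[C@H](CC=C(C)C)Cc1c(OCOC)cc(OC)cc1OCOC | intermediate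
14 | N-methoxy-N-methylacetamide | CC(=O)N(C)OC | starting material
15 | {6-methoxy-2,4-bis(methoxymethoxy)-3-[(R)-lavandulyl]phenyl}lithium | C=C(C)[C@H](CC=C(C)C)Cc1c(OCOC)cc(OC)c([Li])c1OCOC | intermediate (not isolated)
16 | 1-{6-methoxy-2,4-bis(methoxymethoxy)-3-[(R)-lavandulyl]phenyl}ethan-1-one | C=C(C)[C@H](CC=C(C)C)Cc1c(OCOC)cc(OC)c(C(C)=O)c1OCOC | intermediate
17 | 1-{2-hydroxy-6-methoxy-4-(methoxymethoxy)-3-[(R)-lavandulyl]phenyl}ethan-1-one | C=C(C)[C@H](CC=C(C)C)Cc1c(OCOC)cc(OC)c(C(C)=O)c1O | intermediate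
18 | 2,4-dihydroxybenzaldehyde | O=Cc1ccc(O)cc1O | starting material
19 | 2,4-bis(methoxymethoxy)benzaldehyde | COCOc1ccc(C=O)c(OCOC)c1 | intermediate
20 | (E)-3-[2,4-bis(methoxymethoxy)phenyl]-1-{2-hydroxy-6-methoxy-4-(methoxymethoxy)-3-[(R)-lavandulyl]phenyl}prop-2-en-1-one | C=C(C)[C@H](CC=C(C)C)Cc1c(OCOC)cc(OC)c(C(=O)/C=C/c2ccc(OCOC)cc2OCOC)c1O | intermediate (not isolated)
21 | 2-[2,4-bis(methoxymethoxy)phenyl]-5-methoxy-7-(methoxymethoxy)-8-[(R)-lavandulyl]-2,3-dihydro-4H-chromen-4-one, ca. 1:1 C2 epimers | C=C(C)[C@H](CC=C(C)C)Cc1c(OCOC)cc(OC)c2c1OC(c1ccc(OCOC)cc1OCOC)CC2=O | intermediate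
22 | (2S)-2-[2,4-bis(methoxymethoxy)phenyl]-5-methoxy-7-(methoxymethoxy)-8-[(R)-lavandulyl]-2,3-dihydro-4H-chromen-4-one | C=C(C)[C@H](CC=C(C)C)Cc1c(OCOC)cc(OC)c2c1O[C@H](c1ccc(OCOC)cc1OCOC)CC2=O | intermediate
23 | kurarinone | C=C(C)[C@H](CC=C(C)C)Cc1c(O)cc(OC)c2c1O[C@H](c1ccc(O)cc1O)CC2=O | target

## Step count and risks

Total steps: 12. Longest linear sequence: 10 steps (1–4, 6–8, 10–12).

**Step 6 (aryl–lavandulyl bond).** The β-branched iodide 9 may eliminate instead of substituting. The fallback sets out from 11 and 9 and comes back at 13. Compound 11 is lithiated as before and quenched with iodine to 2-iodo-5-methoxy-1,3-bis(methoxymethoxy)benzene F1. Iodide 9 is inserted with zinc dust and LiCl (THF, 40 °C) to [(2S)-5-methyl-2-(prop-1-en-2-yl)hex-4-en-1-yl]zinc iodide F2, used in solution. Negishi coupling of the two with Pd(OAc)2 and SPhos (THF, 50 °C) gives 13.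

**Step 8 (selective removal of one MOM group).** The para MOM ether may be lost as well. The fallback sets out from 16 and comes back at 17. Both MOM groups are removed (HCl, MeOH, 40 °C) to 1-{2,4-dihydroxy-6-methoxy-3-[(R)-lavandulyl]phenyl}ethan-1-one F3. Only the non-chelated 4-hydroxyl is then re-protected (MOMCl 1.05 equiv., K2CO3, acetone, rt), since the 2-hydroxyl is hydrogen-bonded to the ketone, and this gives 17.

**Step 11 (kinetic resolution).** The electron-rich 5-methoxy ketone may reduce slowly or unselectively, and the yield cannot exceed half. The fallback sets out from 17 and comes back at 22, building C2 by enantioselective C–C bond formation instead.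
- Compound 17 is heated with N,N-dimethylformamide dimethyl acetal (90 °C) to the enaminone (E)-3-(dimethylamino)-1-{2-hydroxy-6-methoxy-4-(methoxymethoxy)-3-[(R)-lavandulyl]phenyl}prop-2-en-1-one F4.
- Warming F4 with AcOH in toluene closes it to the chromone 5-methoxy-7-(methoxymethoxy)-8-[(R)-lavandulyl]-4H-chromen-4-one F5.
- Commercial 4-bromoresorcinol is protected (NaH, MOMCl, DMF) to 1-bromo-2,4-bis(methoxymethoxy)benzene F6.
- F6 is converted (n-BuLi, THF, −78 °C; B(OiPr)3; H2O) into [2,4-bis(methoxymethoxy)phenyl]boronic acid F7.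
- Hayashi–Miyaura 1,4-addition of F7 to F5 with [RhOH(cod)]2 and (S)-MeO-F12-BIPHEP (toluene/H2O, rt) gives 22. The (S) ligand hand is predicted by analogy with cyclohexenone and should be confirmed on the parent chromone first.

## Further compounds

F1 | step 6 | 2-iodo-5-methoxy-1,3-bis(methoxymethoxy)benzene | COCOc1cc(OC)cc(OCOC)c1I
F2 | step 6 | [(2S)-5-methyl-2-(prop-1-en-2-yl)hex-4-en-1-yl]zinc iodide | C=C(C)[C@H](CC=C(C)C)C[Zn]I
F3 | step 8 | 1-{2,4-dihydroxy-6-methoxy-3-[(2R)-5-methyl-2-(prop-1-en-2-yl)hex-4-en-1-yl]phenyl}ethan-1-one | C=C(C)[C@H](CC=C(C)C)Cc1c(O)cc(OC)c(C(C)=O)c1O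
F4 | step 11 | (E)-3-(dimethylamino)-1-{2-hydroxy-6-methoxy-4-(methoxymethoxy)-3-[(R)-lavandulyl]phenyl}prop-2-en-1-one | C=C(C)[C@H](CC=C(C)C)Cc1c(OCOC)cc(OC)c(C(=O)/C=C/N(C)C)c1O
F5 | step 11 | 5-methoxy-7-(methoxymethoxy)-8-[(R)-lavandulyl]-4H-chromen-4-one | C=C(C)[C@H](CC=C(C)C)Cc1c(OCOC)cc(OC)c2c1OC=CC2=O
F6 | step 11 | 1-bromo-2,4-bis(methoxymethoxy)benzene | COCOc1ccc(Br)c(OCOC)c1
F7 | step 11 | [2,4-bis(methoxymethoxy)phenyl]boronic acid | COCOc1ccc(B(O)O)c(OCOC)c1
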